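## Structural features

The target is a 1H-indole: a benzene ring fused across the C3a–C7a bond to a pyrrole ring, flat and aromatic, with no stereocentre and no side chain. All four substituents are bromine atoms, two on the pyrrole ring (C2, C3) and two on the benzene ring (C4, C7), so C5–H, C6–H and N1–H are the only hydrogens. The C4 and C7 bromines flank the ring fusion; electrophilic bromination of an indole would go to C3 and then C5/C6, so this pattern must come from a pre-brominated benzene. The C2 bromine next to N1 is the second problem, because electrophiles prefer C3 and a C2 halogen normally calls for C2 metalation, which sits badly with three other C–Br bonds. The fragile points are the aryl C–Br bonds (no palladium, copper, alkyllithium or dissolving metal once they are in place) and the free N–H 2,3-dibromoindole unit, which is sensitive to acid, light and oxidants. The real difficulty is therefore chemoselective ring construction among several C–Br bonds, not skeletal complexity. The key step uses the N1–C2(Br) unit: C2 with its bromine is read as the terminal carbon of a 2,2-dibromovinyl group attached to the future C3a, so that closing N1–C2 expels one bromide and keeps the other. C3, the natural nucleophilic position of the pyrrole ring, is left for the last bromine.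

## Logic of the disconnections

**11 to 10.** The C3–Br bond is cut. C3 is the innate site of electrophilic substitution in an N–H indole, and in 10 the positions C2, C4 and C7 are already occupied while C5 and C6 lie on a deactivated ring. The gain is that the most sensitive array, the free 2,3-dibromoindole, exists only in the final step. The forward step must brominate an electron-poor indole once, next to the peri C4 bromine, without oxidising it.

**10 to 9.** The N1–S bond is cut. The sulfonyl group is wanted for the ring closure, where it makes N–H acidic, but not in the target. The forward step must break N–S by attack at sulfur, without reducing any C–Br bond and without substitution at C2.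

**9 to 7, through 8.** The N1–C2 bond of the pyrrole ring is cut. C2 and its bromine become the CBr2 terminus of a dibromovinyl group and N1 becomes a sulfonamide N–H ortho to it. This removes the heterocycle and leaves a 1,2,3,4-tetrasubstituted benzene. The forward step must be an ionic, metal-free closure that touches only the vinylic bromides.

**7 to 5 and 6.** The C=C bond between the future C3 and C2 is cut as a Wittig-type olefination of an aryl aldehyde. Compound 6 supplies C2 together with both of its bromines. The ylide must cope with an acidic N–H and a formyl group substituted on both ortho positions.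

**5 to 3 and 4.** The aryl C–N bond (future C7a–N1) is cut as a nucleophilic aromatic substitution of fluoride ortho to the formyl group. The nitrogen arrives already sulfonylated, so no separate protection step is needed. Fluoride must be displaced in preference to the bromide that is also ortho to the formyl group.

**3 to 1, through 2.** The aryl–CHO bond (future C3a–C3) is cut. The only C–H of 1 flanked by fluorine and bromine is the most acidic and is exactly the position needed. A lithium amide, not an alkyllithium, and low temperature are required so that the bromines are neither exchanged nor eliminated.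

## Other disconnections considered

**Alternative 1:** The cut goes through the benzene ring at C3a–C4 and C7–C7a. C4–C7 with both bromines would come from 2,5-dibromothiophene 1,1-dioxide A1, and C3a, C7a and the nitrogen ring from tert-butyl 2,3-dihydro-1H-pyrrole-1-carboxylate A2. Forward, A1 would act as an electron-poor diene toward the enecarbamate alkene of A2 in an inverse-demand Diels–Alder reaction. The bridged sulfone would then lose SO2 cheletropically to give the racemic cis-fused tert-butyl 4,7-dibromo-2,3,3a,7a-tetrahydro-1H-indole-1-carboxylate A3.
- In its favour: the polarity of the partners is matched, the diene is symmetric so no regiochemical question arises, and two C–C bonds form at once.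
- Better than the chosen plan: no strong base, cryogenic step or transition metal is needed.
- Equal to the chosen plan: the C4 and C7 bromines are fixed by the building block.
- Against it: A3 is four hydrogens short of an indole. Aromatising the diene ring competes with double-bond migration and loss of HBr, which would cost a ring bromine. A1 tends to dimerise.
- After Boc removal the route reaches 4,7-dibromo-1H-indole A4, where both C3 and C2 must still be brominated. The C2 bromination is a less selective electrophilic process, whereas the chosen plan installs C2–Br during ring closure.
- Step economy: oxidation to A1, cycloaddition, two dehydrogenation stages, deprotection and dibromination come to about six steps, a draw. The chosen plan is preferred because every bromine is placed by construction and no redox adjustment of the skeleton is needed.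

**Alternative 2:** Three bonds are cut together, C3a–C7a, C4–C5 and C6–C7, leading to N-(bromoethynyl)-N-(4-bromobut-3-yn-1-yl)-4-methylbenzenesulfonamide A5 and acetylene A6. Forward, Cp*RuCl(cod), a divalent ruthenium complex, would couple the two bromoalkyne units to a ruthenacycle, insert A6 and release 4,7-dibromo-1-tosylindoline A7 by reductive elimination.
- Better than the chosen plan: both rings and three C–C bonds form in one catalytic, atom-economic step.
- Equal to the chosen plan: the benzenoid bromines are located by the alkyne termini.
- Against it: A5 contains an N-bromoethynyl sulfonamide, a sensitive and little-explored group, and needs its own multi-step assembly (N-alkynylation and two terminal brominations).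
- The catalytic step would have to outrun self-trimerisation of A6 and dimerisation of A5, and leave the C(sp)–Br bonds intact at the metal.
- A7 is an indoline, so dehydrogenation, C2 bromination, detosylation and C3 bromination would follow.
- Step economy: eight or more steps, with the least precedented reaction in the middle. The chosen plan is shorter and rests on an ionic closure that cannot engage the aryl bromides.

**Alternative 3:** The cut is N1–C7a. 2,5-Dibromobenzaldehyde A8 would be condensed with ethyl azidoacetate A9 to ethyl (Z)-2-azido-3-(2,5-dibromophenyl)prop-2-enoate A10. Thermolysis would release N2 and close the vinyl nitrene (or its 2H-azirine) onto the only free ortho carbon, giving ethyl 4,7-dibromo-1H-indole-2-carboxylate A11.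
- Equal to the chosen plan: the regiochemistry is unambiguous because the other ortho position carries bromine, and the closure is metal-free and spares the aryl bromides.
- Better than the chosen plan: the N–H indole is formed directly with no sulfonyl group to remove, and the indole core is reached in two steps from catalogue materials.
- Against it: C2 carries an ester where bromine is wanted. That means saponification and then either a bromodecarboxylation or decarboxylation to A4 followed by double bromination.
- Thermal decarboxylation of indole-2-carboxylic acids usually needs copper at high temperature, which endangers the aryl bromides.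
- A9 and A10 are energetic azides and the thermolysis evolves gas near 140 °C, so the chosen plan is safer.
- Step economy: about five steps if the bromodecarboxylation works, one fewer than the chosen plan, so here the alternative is equal or better. The chosen plan is preferred on safety and because C2–Br is made directly instead of by exchanging a carboxyl group.

Key step: step 4

Remark: compounds 1, 4 and 6 are catalogue chemicals; compound 3 is also sold, and buying it would remove step 1.
Remark: the 3,6-dibromo-2-formyl pattern of 5 maps onto C4, C7 and C3 of the indole, so the anilide skeleton is used unchanged with tosyl as the sulfonyl group.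

## Route

**Step 1**
Reactants: 1 1,4-dibromo-2-fluorobenzene
Product: 3 3,6-dibromo-2-fluorobenzaldehyde, via aryllithium 2 (not isolated)
Conditions: LiN(iPr)2 (1.1 equiv, commercial solution), THF, −78 °C, 45 min; DMF (1.5 equiv), −78 °C; aq. HCl
Reagents that add atoms: N,N-dimethylformamide, CN(C)C=O
Why: Directed ortho-metalation and formylation: the C–H between fluorine and bromine is the most acidic ring position, the lithium amide removes it without bromine–lithium exchange, and at −78 °C aryllithium 2 is kept from aryne formation until DMF traps it.

**Step 2**
Reactants: 3 3,6-dibromo-2-fluorobenzaldehyde; 4 p-toluenesulfonamide (1.3 equiv)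
Product: 5 N-(3,6-dibromo-2-formylphenyl)-4-methylbenzenesulfonamide
Conditions: K2CO3 (2.5 equiv), DMSO, 85 °C; aq. HCl to pH 3
Reagents that add atoms: none
Why: Nucleophilic aromatic substitution (SNAr): the ortho formyl group, helped inductively by the neighbouring bromine, stabilises the Meisenheimer adduct, and fluoride is displaced far faster than the bromide that is also ortho to the formyl group; the product is held as its potassium salt, which blocks a second arylation, and any N-sulfonyl imine formed at the aldehyde reverts on acidic work-up.

**Step 3**
Reactants: 5 N-(3,6-dibromo-2-formylphenyl)-4-methylbenzenesulfonamide; 6 carbon tetrabromide (2 equiv)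
Product: 7 N-[3,6-dibromo-2-(2,2-dibromovinyl)phenyl]-4-methylbenzenesulfonamide
Conditions: PPh3 (4 equiv), CH2Cl2, 0 °C to rt
Reagents that add atoms: none
Why: Ramirez dibromo-olefination (first stage of the Corey–Fuchs sequence): Ph3P=CBr2 formed from PPh3 and 6 undergoes a Wittig reaction with the aldehyde; the excess of ylide covers what the sulfonamide N–H protonates, and the alkene has no geometry to control because its terminus carries two bromines.

**Step 4**
Reactants: 7 N-[3,6-dibromo-2-(2,2-dibromovinyl)phenyl]-4-methylbenzenesulfonamide
Product: 9 2,4,7-tribromo-1-tosylindole, via bromoalkyne 8 (not isolated)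
Conditions: Cs2CO3 (2.5 equiv), dry DMF, 70 °C, N2, dark
Reagents that add atoms: none
Why: Cs2CO3 first removes the acidic sulfonamide N–H and then the vinylic hydrogen, which lies anti to one bromine, so that E2 loss of HBr gives bromoalkyne 8. The sulfonamide nitrogen then adds in the plane of the ring to the bromine-bearing alkyne carbon, and protonation of the resulting C3 vinyl anion by hydrogencarbonate completes the aromatic pyrrole ring; a direct addition–elimination at the dibromovinyl carbon would give the same product. The closest known reaction type is the transition-metal-free, carbonate- or fluoride-mediated cyclisation of 2-(2,2-dibromovinyl)-N-sulfonylanilines to 2-bromoindoles. The one ring closed is the pyrrole ring, by a 5-endo-dig N1–C2 closure (5-endo-trig in the addition–elimination variant). No stereocentre is formed. The step needs chemoselectivity among four C–Br bonds: without palladium or copper the two aryl bromides are inert to carbonate, and only the vinylic dibromide has a β-hydrogen for elimination and an electrophilic carbon within reach of nitrogen. Regioselectivity is secured by geometry, since attack on the aryl-bearing alkyne carbon would need a four-membered ring, so the bromine that is not expelled ends up on C2. Dry aprotic conditions should keep the tosyl group on nitrogen, and if some is lost the product is simply 10.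

**Step 5**
Reactants: 9 2,4,7-tribromo-1-tosylindole
Product: 10 2,4,7-tribromo-1H-indole
Conditions: KOH (4 equiv), THF–H2O (2:1), cetyltrimethylammonium bromide (10 mol %), 45 °C; aq. NH4Cl
Reagents that add atoms: none
Why: Nucleophilic desulfonylation: hydroxide attacks sulfur and expels the tribromoindolide, a good leaving group whose departure also relieves the crowding of the tosyl group between the C2 and C7 bromines; alcohol-free conditions avoid alkyl tosylates that could N-alkylate, and no reducing agent touches the C–Br bonds.

**Step 6**
Reactants: 10 2,4,7-tribromo-1H-indole
Product: 11 2,3,4,7-tetrabromo-1H-indole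
Conditions: NBS (1.05 equiv), dry DMF, 0 °C, dark; aq. Na2S2O3
Reagents that add atoms: N-bromosuccinimide, O=C1CCC(=O)N1Br
Why: Electrophilic aromatic substitution at C3, the enamine-like position of the N–H indole and the only unsubstituted carbon of the pyrrole ring; C5 and C6 lie on a doubly brominated, deactivated ring, so one equivalent at low temperature should stop at the tetrabromide.

## Compound list

1 | 1,4-dibromo-2-fluorobenzene | Fc1cc(Br)ccc1Br | starting material
2 | (3,6-dibromo-2-fluorophenyl)lithium (aryllithium, formed in the flask) | [Li]c1c(F)c(Br)ccc1Br | intermediate
3 | 3,6-dibromo-2-fluorobenzaldehyde | O=Cc1c(F)c(Br)ccc1Br | intermediate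
4 | p-toluenesulfonamide | Cc1ccc(cc1)S(N)(=O)=O | starting material
5 | N-(3,6-dibromo-2-formylphenyl)-4-methylbenzenesulfonamide | O=Cc1c(Br)ccc(Br)c1NS(=O)(=O)c1ccc(C)cc1 | intermediate
6 | carbon tetrabromide | BrC(Br)(Br)Br | starting material
7 | N-[3,6-dibromo-2-(2,2-dibromovinyl)phenyl]-4-methylbenzenesulfonamide | BrC(Br)=Cc1c(Br)ccc(Br)c1NS(=O)(=O)c1ccc(C)cc1 | intermediate
8 | N-[3,6-dibromo-2-(bromoethynyl)phenyl]-4-methylbenzenesulfonamide (bromoalkyne, formed in the flask) | BrC#Cc1c(Br)ccc(Br)c1NS(=O)(=O)c1ccc(C)cc1 | intermediate
9 | 2,4,7-tribromo-1-tosylindole (2,4,7-tribromo-1-(4-methylbenzenesulfonyl)-1H-indole) | Brc1cc2c(Br)ccc(Br)c2n1S(=O)(=O)c1ccc(C)cc1 | intermediate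
10 | 2,4,7-tribromo-1H-indole | Brc1cc2c(Br)ccc(Br)c2[nH]1 | intermediate
11 | 2,3,4,7-tetrabromo-1H-indole | Brc1[nH]c2c(Br)ccc(Br)c2c1Br | target

## Step count and least certain steps

Total step count: 6. Longest linear sequence: 6 steps (1 to 11).

**Step 4 (key step).**
- What may go wrong: slow ring closure, because the nitrogen anion is a weak nucleophile wedged next to an ortho bromine. The bromoalkyne stage would then linger and be consumed by oligomerisation or by amine impurities of the solvent. Premature loss of the sulfonyl group is harmless, since it leads to 10.
- Fallback, from 5 back to 9: the C2 bromine is introduced by directed metalation instead.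
  - Homologate 5 with dimethyl (1-diazo-2-oxopropyl)phosphonate and K2CO3 in MeOH (Ohira–Bestmann) to N-(3,6-dibromo-2-ethynylphenyl)-4-methylbenzenesulfonamide F1.
  - Cyclise with catalytic Cu(OAc)2 (divalent copper as a π-Lewis acid) in 1,2-dichloroethane at 70 °C to 4,7-dibromo-1-tosylindole F2.
  - Deprotonate at C2 with LiN(iPr)2 in THF at −78 °C and quench with 1,2-dibromo-1,1,2,2-tetrachloroethane to give 9.

**Step 2.**
- What may go wrong: incomplete displacement, because the sulfonamide anion is a weak, bulky nucleophile attacking a carbon wedged between the formyl group and a bromine. Reversible condensation at the aldehyde and slow base-induced degradation at the required temperature would compete.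
- Fallback, from 3 back to 5: a small, strong nitrogen nucleophile is used and the sulfonyl group is added afterwards.
  - Displace fluoride with 2,4-dimethoxybenzylamine (K2CO3, DMSO, 60 °C; mild aqueous acid to hydrolyse any imine) to give 3,6-dibromo-2-[(2,4-dimethoxybenzyl)amino]benzaldehyde F3.
  - Cleave the benzyl group with CF3CO2H and 1,3-dimethoxybenzene as cation scavenger in CH2Cl2 to give 2-amino-3,6-dibromobenzaldehyde F4.
  - Sulfonylate with TsCl in pyridine at 60 °C to give 5.

**Step 3.**
- What may go wrong: protonation of the ylide by the acidic sulfonamide N–H, and sluggish Wittig addition to a formyl group that is hindered on both sides and hydrogen-bonded to N–H.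
- Fallback, from 5 back to 7: the N–H is masked during the olefination.
  - Treat 5 with Boc2O, Et3N and catalytic 4-(dimethylamino)pyridine in CH2Cl2 to give tert-butyl (3,6-dibromo-2-formylphenyl)(tosyl)carbamate F5.
  - Olefinate with CBr4/PPh3 in CH2Cl2 at 0 °C to give tert-butyl [3,6-dibromo-2-(2,2-dibromovinyl)phenyl](tosyl)carbamate F6.
  - Remove the Boc group with CF3CO2H in CH2Cl2 to give 7.

**Step 6.**
- What may go wrong: N-bromination and oxidation of the sensitive free N–H bromoindole, misdirected bromination if the peri C4 bromine slows attack at C3, and decomposition of the product during work-up.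
- Fallback, from 9 to 11: the order of the last two operations is reversed so that the bromination is done on the robust N-sulfonyl compound.
  - Brominate 9 at C3 with Br2 and NaOAc in AcOH/CH2Cl2 at rt to give 2,3,4,7-tetrabromo-1-tosylindole F7.
  - Remove the sulfonyl group with KOH in THF–H2O as in step 5 to give 11.

## Further compounds

F1 | step 4 | N-(3,6-dibromo-2-ethynylphenyl)-4-methylbenzenesulfonamide | C#Cc1c(Br)ccc(Br)c1NS(=O)(=O)c1ccc(C)cc1
F2 | step 4 | 4,7-dibromo-1-tosylindole (4,7-dibromo-1-(4-methylbenzenesulfonyl)-1H-indole) | Cc1ccc(cc1)S(=O)(=O)n1ccc2c(Br)ccc(Br)c21
F3 | step 2 | 3,6-dibromo-2-[(2,4-dimethoxybenzyl)amino]benzaldehyde | COc1ccc(CNc2c(Br)ccc(Br)c2C=O)c(OC)c1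
F4 | step 2 | 2-amino-3,6-dibromobenzaldehyde | Nc1c(Br)ccc(Br)c1C=O
F5 | step 3 | tert-butyl (3,6-dibromo-2-formylphenyl)(tosyl)carbamate | CC(C)(C)OC(=O)N(c1c(Br)ccc(Br)c1C=O)S(=O)(=O)c1ccc(C)cc1
F6 | step 3 | tert-butyl [3,6-dibromo-2-(2,2-dibromovinyl)phenyl](tosyl)carbamate | CC(C)(C)OC(=O)N(c1c(Br)ccc(Br)c1C=C(Br)Br)S(=O)(=O)c1ccc(C)cc1
F7 | step 6 | 2,3,4,7-tetrabromo-1-tosylindole (2,3,4,7-tetrabromo-1-(4-methylbenzenesulfonyl)-1H-indole) | Cc1ccc(cc1)S(=O)(=O)n1c(Br)c(Br)c2c(Br)ccc(Br)c21
A1 | alternative 1 | 2,5-dibromothiophene 1,1-dioxide | O=S1(=O)C(Br)=CC=C1Br
A2 | alternative 1 | tert-butyl 2,3-dihydro-1H-pyrrole-1-carboxylate | CC(C)(C)OC(=O)N1CCC=C1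
A3 | alternative 1 | tert-butyl cis-4,7-dibromo-2,3,3a,7a-tetrahydro-1H-indole-1-carboxylate (racemic) | CC(C)(C)OC(=O)N1CC[C@@H]2C(Br)=CC=C(Br)[C@H]12
A4 | alternative 1 | 4,7-dibromo-1H-indole | Brc1ccc(Br)c2[nH]ccc12
A5 | alternative 2 | N-(bromoethynyl)-N-(4-bromobut-3-yn-1-yl)-4-methylbenzenesulfonamide | BrC#CCCN(C#CBr)S(=O)(=O)c1ccc(C)cc1
A6 | alternative 2 | acetylene (ethyne) | C#C
A7 | alternative 2 | 4,7-dibromo-1-tosylindoline | Brc1ccc(Br)c2c1CCN2S(=O)(=O)c1ccc(C)cc1
A8 | alternative 3 | 2,5-dibromobenzaldehyde | O=Cc1cc(Br)ccc1Br
A9 | alternative 3 | ethyl azidoacetate | CCOC(=O)CN=[N+]=[N-]
A10 | alternative 3 | ethyl (Z)-2-azido-3-(2,5-dibromophenyl)prop-2-enoate | CCOC(=O)/C(N=[N+]=[N-])=C/c1cc(Br)ccc1Br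
A11 | alternative 3 | ethyl 4,7-dibromo-1H-indole-2-carboxylate | CCOC(=O)c1cc2c(Br)ccc(Br)c2[nH]1
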